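## Retrosynthetic overview

1. Numbering used throughout: C1 = quaternary epoxide carbon (farnesyl), C2 = C=O, C3=C4 alkene (C4 bears CH2OAc), C5 = C=O, C6 = epoxide CH, O7. The core is a pseudo-symmetric 2,5-disubstituted p-quinone, so the two enone halves (C1=C6 to be epoxidised, C3=C4 to be kept) must be told apart.
2. Target 16 ⇐ C5 ketal hydrolysis and O-acetylation ⇐ epoxy quinone monoketal 14 ⇐ hydroxyl-directed, tartrate-mediated nucleophilic epoxidation of quinone monoketal 13. This sets C1 and C6 together and closes the oxirane, the second and last ring.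
3. 13 ⇐ iodane/MeOH dearomatisation of p-methoxyphenol 12, in which C2–OH (free) and C5–OMe are already differentiated.
4. 12 ⇐ Dötz benzannulation. The carbocycle C1–C6 (first ring) is assembled from three components: alkenyl Fischer carbene 6 (C3, C4, C5), one CO ligand (C2) and farnesylacetylene 9 (C1, C6). Bonds formed: C1–C2, C2–C3 and C5–C6.
5. This puts farnesyl ortho to the free OH and CH2O ortho to OMe without any arene substitution chemistry; 6 and 9 come from 2-bromoallyl alcohol and farnesyl bromide.

Key step: step 4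

Assumption: L-(+)-diisopropyl tartrate is taken to deliver the (1R,6S) epoxide by analogy with hydroxymethyl-directed tartrate epoxidations of 6-allyl quinone monoketals; if the first run should give the antipode, D-(−)-DIPT is used with no other change.

## Route

Step 1
Reactants: 1 2-bromoprop-2-en-1-ol
Product: 2 [(2-bromoprop-2-en-1-yl)oxy]tri(propan-2-yl)silane
Conditions: TIPSCl, imidazole, DMF, 0 °C to rt
Reagents that add atoms: triisopropylsilyl chloride (TIPSCl), CC(C)[Si](Cl)(C(C)C)C(C)C
Why: Imidazole-promoted silylation of a primary alcohol; the bulky TIPS group is chosen because it should resist 1,3 O→C silyl migration in the vinyllithium of step 2 and still falls to fluoride.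

Step 2
Reactants: 2 [(2-bromoprop-2-en-1-yl)oxy]tri(propan-2-yl)silane; 3 hexacarbonylchromium(0)
Product: 6 pentacarbonyl{1-methoxy-2-[(triisopropylsilyloxy)methyl]prop-2-en-1-ylidene}chromium(0), via vinyllithium 4 (not isolated), via lithium acylchromate 5 (not isolated)
Conditions: t-BuLi (2.1 equiv), Et2O, −78 °C; Cr(CO)6, −78 °C to rt; then Me3OBF4, CH2Cl2, 0 °C
Reagents that add atoms: trimethyloxonium tetrafluoroborate, C[O+](C)C.F[B-](F)(F)F
Why: Fischer carbene synthesis, in which Br/Li exchange gives the 2-propenyllithium, this adds to a CO ligand of Cr(CO)6 to give the acylchromate, and O-methylation with Meerwein's salt gives the alkoxycarbene, as for simple isopropenyl complexes.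

Step 3
Reactants: 7 (2E,6E)-1-bromo-3,7,11-trimethyldodeca-2,6,10-triene (farnesyl bromide); 8 ethynylmagnesium bromide
Product: 9 (4E,8E)-5,9,13-trimethyltetradeca-4,8,12-trien-1-yne
Conditions: 8 (2.5 equiv), CuCl (5 mol %), THF, 0 °C to 45 °C
Reagents that add atoms: none
Why: Copper-catalysed SN2 coupling of a primary allylic bromide with an alkynyl Grignard reagent should give the skipped 1,4-enyne at the unhindered α-carbon with retention of the 2E geometry, since the fully substituted γ-carbon disfavours SN2'.

Step 4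
Reactants: 6 pentacarbonyl{1-methoxy-2-[(triisopropylsilyloxy)methyl]prop-2-en-1-ylidene}chromium(0); 9 (4E,8E)-5,9,13-trimethyltetradeca-4,8,12-trien-1-yne
Product: 12 5-(hydroxymethyl)-4-methoxy-2-[(2E,6E)-3,7,11-trimethyldodeca-2,6,10-trien-1-yl]phenol, via tricarbonylchromium arene complex 10 (not isolated), via silyl ether phenol 11 (not isolated)
Conditions: 9 (1.5 equiv), THF (0.05 M), 50 °C, Ar; then air, Et2O, rt, Celite filtration; then TBAF, THF, 0 °C to rt, Ar; aq NH4Cl
Reagents that add atoms: none
Why: Dötz benzannulation: loss of one CO from 6, regioselective insertion of the terminal alkyne into Cr=C (its CH carbon C6 bonds to the carbene carbon C5, so the farnesyl-bearing carbon C1 ends next to the CO-derived carbon C2), CO insertion to the η4-vinylketene and 6π-electrocyclic ring closure (C2–C3 bond, the only ring closure, thermally allowed disrotatory mode), then enol-to-phenol tautomerisation, should give arene complex 10. Air strips the Cr(CO)3 unit to give 11, and fluoride cleaves the primary TIPS ether to give 12. The closest known reaction type is the benzannulation of alkenyl(methoxy)carbene chromium complexes with terminal alkynes, including alkynes that carry polyprenyl chains. No stereocentre is formed; the step fixes constitution, with farnesyl ortho to the free OH (C1/C2) and the oxymethyl group ortho to OMe (C4/C5), which is the differentiation of the two enone halves that steps 5 and 6 rely on. The selectivities needed are the regiochemistry of alkyne insertion, secured by the steric difference between H and CH2R on a terminal alkyne, and chemoselectivity for the alkyne over the three trisubstituted alkenes, which should be inert to a Fischer carbene at 50 °C and, as part of a 1,4-enyne, cannot cyclopropanate intramolecularly.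

Step 5
Reactants: 12 5-(hydroxymethyl)-4-methoxy-2-[(2E,6E)-3,7,11-trimethyldodeca-2,6,10-trien-1-yl]phenol
Product: 13 5-(hydroxymethyl)-4,4-dimethoxy-2-[(2E,6E)-3,7,11-trimethyldodeca-2,6,10-trien-1-yl]cyclohexa-2,5-dien-1-one
Conditions: PhI(OAc)2 (1.1 equiv), MeOH, 0 °C; NaHCO3
Reagents that add atoms: methanol, CO
Why: λ3-Iodane oxidative dearomatisation of a p-methoxyphenol in methanol, in which MeOH attacks the aryloxy-iodane at the para carbon that already carries OMe (C5) to give the quinone monoketal, the phenol being oxidised far faster than the chain alkenes or the primary alcohol at 0 °C.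

Step 6
Reactants: 13 5-(hydroxymethyl)-4,4-dimethoxy-2-[(2E,6E)-3,7,11-trimethyldodeca-2,6,10-trien-1-yl]cyclohexa-2,5-dien-1-one
Product: 14 (1R,6S)-4-(hydroxymethyl)-5,5-dimethoxy-1-[(2E,6E)-3,7,11-trimethyldodeca-2,6,10-trien-1-yl]-7-oxabicyclo[4.1.0]hept-3-en-2-one
Conditions: Ph3COOH (3 equiv), NaHMDS (2.6 equiv), L-(+)-DIPT (1.3 equiv), 4 Å MS, toluene, −60 to −40 °C; aq NH4Cl
Reagents that add atoms: trityl hydroperoxide, OOC(c1ccccc1)(c1ccccc1)c1ccccc1
Why: Tartrate-mediated, hydroxyl-directed nucleophilic epoxidation of a quinone monoketal (Weitz–Scheffer type, known for 3-hydroxymethyl-6-allyl quinone monoketals): the sodium alkoxide of the C4 CH2OH group and the sodium tartrate hold the trityl peroxide over C6, the only unsubstituted β-carbon (C4 is fully substituted and the C5 ketal removes the second carbonyl), the C1 enolate closes onto the O–O bond, and the tartrate enantiomer selects the enantiotopic face so that C1 (R) and C6 (S) are set together as the cis-oxirane, while the electron-rich chain alkenes should be inert to the peroxide anion.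

Step 7
Reactants: 14 (1R,6S)-4-(hydroxymethyl)-5,5-dimethoxy-1-[(2E,6E)-3,7,11-trimethyldodeca-2,6,10-trien-1-yl]-7-oxabicyclo[4.1.0]hept-3-en-2-one
Product: 15 {(1R,6S)-5,5-dimethoxy-2-oxo-1-[(2E,6E)-3,7,11-trimethyldodeca-2,6,10-trien-1-yl]-7-oxabicyclo[4.1.0]hept-3-en-4-yl}methyl acetate
Conditions: Ac2O, pyridine, DMAP (cat.), CH2Cl2, 0 °C
Reagents that add atoms: acetic anhydride, CC(=O)OC(C)=O
Why: DMAP-catalysed O-acylation of a primary alcohol, done while the second carbonyl is still masked so that the base-sensitive ene-dione is never exposed to pyridine; no stereocentre is touched.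

Step 8
Reactants: 15 {(1R,6S)-5,5-dimethoxy-2-oxo-1-[(2E,6E)-3,7,11-trimethyldodeca-2,6,10-trien-1-yl]-7-oxabicyclo[4.1.0]hept-3-en-4-yl}methyl acetate
Product: 16 {(1R,6S)-2,5-dioxo-1-[(2E,6E)-3,7,11-trimethyldodeca-2,6,10-trien-1-yl]-7-oxabicyclo[4.1.0]hept-3-en-4-yl}methyl acetate (CNP0301406.1)
Conditions: 48% aq HF, MeCN, 0 °C to rt (polypropylene vessel)
Reagents that add atoms: water, O
Why: Acid-catalysed hydrolysis of the dimethyl ketal through the C5 oxocarbenium ion should unveil the second carbonyl, while the epoxide (flanked by two electron-poor carbons), the acetate and the chain alkenes should survive dilute aqueous HF, and C1 and C6 cannot epimerise.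

## Compound list

1 | 2-bromoprop-2-en-1-ol | OCC(Br)=C | starting material
2 | [(2-bromoprop-2-en-1-yl)oxy]tri(propan-2-yl)silane | C=C(Br)CO[Si](C(C)C)(C(C)C)C(C)C | intermediate
3 | hexacarbonylchromium(0) | O=C=[Cr](=C=O)(=C=O)(=C=O)(=C=O)=C=O | starting material
4 | {3-[tri(propan-2-yl)silyloxy]prop-1-en-2-yl}lithium (not isolated) | [Li]C(=C)CO[Si](C(C)C)(C(C)C)C(C)C | intermediate
5 | lithium pentacarbonyl{2-[(triisopropylsilyloxy)methyl]prop-2-enoyl}chromate (not isolated) | [Li+].[O-]C(C(=C)CO[Si](C(C)C)(C(C)C)C(C)C)=[Cr](=C=O)(=C=O)(=C=O)(=C=O)=C=O | intermediate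
6 | pentacarbonyl{1-methoxy-2-[(triisopropylsilyloxy)methyl]prop-2-en-1-ylidene}chromium(0) | COC(C(=C)CO[Si](C(C)C)(C(C)C)C(C)C)=[Cr](=C=O)(=C=O)(=C=O)(=C=O)=C=O | intermediate
7 | (2E,6E)-1-bromo-3,7,11-trimethyldodeca-2,6,10-triene (farnesyl bromide) | BrC/C=C(\C)CC/C=C(\C)CCC=C(C)C | starting material
8 | ethynylmagnesium bromide | C#C[Mg]Br | starting material
9 | (4E,8E)-5,9,13-trimethyltetradeca-4,8,12-trien-1-yne | C#CC/C=C(\C)CC/C=C(\C)CCC=C(C)C | intermediate
10 | tricarbonyl(η6-arene)chromium complex of phenol 11 (not isolated; Cr(CO)3 on the arene face, written dot-joined) | COc1cc(C/C=C(\C)CC/C=C(\C)CCC=C(C)C)c(O)cc1CO[Si](C(C)C)(C(C)C)C(C)C.[Cr](=C=O)(=C=O)=C=O | intermediate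
11 | 4-methoxy-5-{[tri(propan-2-yl)silyloxy]methyl}-2-[(2E,6E)-3,7,11-trimethyldodeca-2,6,10-trien-1-yl]phenol (not isolated) | COc1cc(C/C=C(\C)CC/C=C(\C)CCC=C(C)C)c(O)cc1CO[Si](C(C)C)(C(C)C)C(C)C | intermediate
12 | 5-(hydroxymethyl)-4-methoxy-2-[(2E,6E)-3,7,11-trimethyldodeca-2,6,10-trien-1-yl]phenol | COc1cc(C/C=C(\C)CC/C=C(\C)CCC=C(C)C)c(O)cc1CO | intermediate
13 | 5-(hydroxymethyl)-4,4-dimethoxy-2-[(2E,6E)-3,7,11-trimethyldodeca-2,6,10-trien-1-yl]cyclohexa-2,5-dien-1-one | OCC1=CC(=O)C(C/C=C(\C)CC/C=C(\C)CCC=C(C)C)=CC1(OC)OC | intermediate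
14 | (1R,6S)-4-(hydroxymethyl)-5,5-dimethoxy-1-[(2E,6E)-3,7,11-trimethyldodeca-2,6,10-trien-1-yl]-7-oxabicyclo[4.1.0]hept-3-en-2-one | OCC1=CC(=O)[C@]2(C/C=C(\C)CC/C=C(\C)CCC=C(C)C)O[C@@H]2C1(OC)OC | intermediate
15 | {(1R,6S)-5,5-dimethoxy-2-oxo-1-[(2E,6E)-3,7,11-trimethyldodeca-2,6,10-trien-1-yl]-7-oxabicyclo[4.1.0]hept-3-en-4-yl}methyl acetate | CC(=O)OCC1=CC(=O)[C@]2(C/C=C(\C)CC/C=C(\C)CCC=C(C)C)O[C@@H]2C1(OC)OC | intermediate
16 | {(1R,6S)-2,5-dioxo-1-[(2E,6E)-3,7,11-trimethyldodeca-2,6,10-trien-1-yl]-7-oxabicyclo[4.1.0]hept-3-en-4-yl}methyl acetate (C1 R, quaternary epoxide carbon; C6 S, epoxide CH) | CC(=O)OCC1=CC(=O)[C@]2(C/C=C(\C)CC/C=C(\C)CCC=C(C)C)O[C@@H]2C1=O | target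

## Step count and risks

Total step count: 8. Longest linear sequence: 7 (steps 1, 2, 4, 5, 6, 7, 8); step 3 is a one-step branch.

Three steps most likely to fail:

**Step 4.** The benzannulation may stall through incorporation of a second alkyne, decomposition of the vinylcarbene before CO insertion, or loss of the electron-rich phenol during oxidative removal of chromium. The fallback gives up the ring synthesis and functionalises a preformed arene. It sets out from 7 and purchased 5-hydroxy-2-methoxybenzaldehyde F1. The sodium phenoxide of F1 (NaH, toluene) is C-alkylated with 7 at the free ortho position para to the formyl group, the non-polar medium favouring C- over O-alkylation, to give 5-hydroxy-2-methoxy-4-[(2E,6E)-3,7,11-trimethyldodeca-2,6,10-trien-1-yl]benzaldehyde F2. Reduction with NaBH4 in MeOH at 0 °C returns to the route at 12.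

**Step 6.** Facial discrimination may be incomplete, or conjugate addition of the bulky peroxide to the α-substituted enone may be too slow at low temperature. The fallback replaces reagent control by auxiliary control and sets out from 13. Transketalisation with (2R,4R)-pentane-2,4-diol (PPTS, benzene, 4 Å MS) gives the C2-symmetric spiroketal F3, the (4R,6R)-4,6-dimethyl-1,3-dioxane analogue of 13. Substrate-controlled nucleophilic epoxidation (Ph3COOH, KHMDS, toluene, −35 °C), in which the dioxane methyl groups shield one face of C6, should give epoxy spiroketal F4. Acetylation (Ac2O, pyridine) gives F5, and aqueous HF in MeCN releases the diol and comes back to the route at 16. The diol enantiomer is chosen on the same analogy as the tartrate.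

**Step 8.** The neighbouring acetate may participate in the C5 oxocarbenium ion, with acetyl transfer and loss of the ester, or the epoxide may open on prolonged exposure to acid. The fallback inverts the end game and installs the ester under neutral conditions; it sets out from 14. Ketal hydrolysis (aq HF, MeCN) gives (1R,6S)-4-(hydroxymethyl)-1-[(2E,6E)-3,7,11-trimethyldodeca-2,6,10-trien-1-yl]-7-oxabicyclo[4.1.0]hept-3-ene-2,5-dione F6. Lipase-catalysed transesterification (immobilised Candida antarctica lipase B, vinyl acetate, MTBE, rt) then acetylates the primary alcohol and comes back to the route at 16.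

## Further compounds

F1 | step 4 | 5-hydroxy-2-methoxybenzaldehyde (purchased) | COc1ccc(O)cc1C=O
F2 | step 4 | 5-hydroxy-2-methoxy-4-[(2E,6E)-3,7,11-trimethyldodeca-2,6,10-trien-1-yl]benzaldehyde | COc1cc(C/C=C(\C)CC/C=C(\C)CCC=C(C)C)c(O)cc1C=O
F3 | step 6 | spiroketal of 13 with (2R,4R)-pentane-2,4-diol: the C4 carbon of the dienone is C2 of a (4R,6R)-4,6-dimethyl-1,3-dioxane | OCC1=CC(=O)C(C/C=C(\C)CC/C=C(\C)CCC=C(C)C)=CC12O[C@H](C)C[C@@H](C)O2
F4 | step 6 | (1R,6S)-epoxide of F3 (spiroketal analogue of 14) | OCC1=CC(=O)[C@]2(C/C=C(\C)CC/C=C(\C)CCC=C(C)C)O[C@@H]2C13O[C@H](C)C[C@@H](C)O3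
F5 | step 6 | acetate of F4 (spiroketal analogue of 15) | CC(=O)OCC1=CC(=O)[C@]2(C/C=C(\C)CC/C=C(\C)CCC=C(C)C)O[C@@H]2C13O[C@H](C)C[C@@H](C)O3
F6 | step 8 | (1R,6S)-4-(hydroxymethyl)-1-[(2E,6E)-3,7,11-trimethyldodeca-2,6,10-trien-1-yl]-7-oxabicyclo[4.1.0]hept-3-ene-2,5-dione | OCC1=CC(=O)[C@]2(C/C=C(\C)CC/C=C(\C)CCC=C(C)C)O[C@@H]2C1=O
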